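Readings and results were computed with made-up constants.

I wanted one number.

| flask | starting material | remark | time |
|---|---|---|---|
| ash | 28 mM | run made earlier |  |
| oak | 44 mM | run made earlier |  |
| flask | 20 mM |  | 80 min |

| run | time / min | target / % | side product / % |
|---|---|---|---|
| ash | 10.0 | 29 | 8 |
| ash | 20.0 | 39 | 10 |
| ash | 30.0 | 38 | 12 |
| ash | 40.0 | 38 | 12 |
| ash | 50.0 | 42 | 14 |
| oak | 4.00 | 20 | 3 |
| oak | 8.00 | 27 | 1 |
| oak | 15.0 | 28 | 4 |
| oak | 25.0 | 32 | 8 |
| oak | 50.0 | 36 | 15 |

(standard deviation of a reading: 2 percentage points)

- ratio of target to side product at 25 s
- ratio of target to side product at 80 min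
- which of target and side product there is more of at 80 min



I replaced the late stretch of each run by its mean, summing the target and side product readings from 25.0 min onward. The two runs were independent ways to one ratio. Ash, at 28 mM, gave 3.11, and oak, at 44 mM, gave 2.96. Pooled, they gave 3.05. I called this the late split, the late selectivity: summed target over summed side product from that time onward. Scatter in the summed side product moved it by 0.224, but the last readings taken singly gave 3.00 in ash and 2.40 in oak, so the last oak reading lay further from the split than that.

Early on, the two ways parted: ash read 3.62 at 10.0 min, oak 27.0 at 8.00 min. The oak ratio was the one that cheated, for its side product reading of 1% stood below the scatter of 2 percentage points. So I took no figure of my own for 25 s, and for 80 min in the flask I committed to the late split, with target ahead.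

The forecast gave 6 at 25 s, within 3 to 25, adding that “a consecutive route would make it far larger, so the range is skewed high”. For 80 min it gave 2.3, within 1.5 to 3.2, which is lower than my split, and it put target ahead.

The flask gave 91.3 at 25 s and 3.22 at 80 min, with target 48.5% and side product 15.1%, a gap to the split smaller than 0.224.

    starting material ⇌ intermediate A (K = 0.450, k = 0.0527 s⁻¹)
    starting material ⇌ intermediate B (K = 1.65, k = 0.00152 s⁻¹)
    intermediate A → target (k = 0.00581 s⁻¹)
    intermediate A ⇌ intermediate C (K = 1.02, k = 0.00127 s⁻¹)
    intermediate B → side product (k = 9.65 × 10⁻⁴ s⁻¹)
    intermediate C ⇌ intermediate D (K = 2.11, k = 0.00107 s⁻¹)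
    2 starting material → self-condensation product (k = 0.164 M⁻¹ s⁻¹)

In the flask, starting material relaxed with intermediate A at a half-life of 0.0680 min by that step alone, both ways together, but with intermediate B, the way to side product, at 4.73 min by that step alone. The early time of 25 s lies between the two, and there the ratio stood at 91.3.

For the neighbouring flask with 34 mM of starting material, the late split gave 3.05 at 80 min. The computed ratio there was 3.22, with target 40.3% and side product 12.5%.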